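**Strategy.** The route rests on the C6(ring A)–CH2 bond, the last C–C bond formed. A base-free Negishi sp2–sp3 coupling unites the complete (2S)-flavanone, as its C6 iodide, with the complete side chain, as a primary alkylzinc iodide that carries the preset side-chain stereocentre and the silylated carbinol. The step exploits C6 of ring A: lying between O5 and O7, it is the only free position ortho to the chelated 5-OH of a chromone precursor, so iodine can be placed there selectively. The CH2 that is coupled is one carbon away from the side-chain stereocentre, so no stereocentre is touched. The zinc partner derives from (R)-lavandulol; C2 is set by Rh-catalysed asymmetric arylation of the iodochromone.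

Key step: step 10

Assumption: (R)-(−)-lavandulol, the natural enantiomer, is taken as a commercial chiral-pool material; its stereocentre is never touched, and the descriptor changes to S in the target only because the CIP priorities change.

**Step 1**
Reactants: 1 5,7-dihydroxy-4H-chromen-4-one
Product: 2 5-hydroxy-7-(methoxymethoxy)-4H-chromen-4-one
Conditions: MOMCl (1.1 equiv), i-Pr2NEt, CH2Cl2, 0 °C to rt
Reagents that add atoms: chloromethyl methyl ether, COCCl
Why: Williamson-type O-alkylation (MOM protection); the 7-OH is the acidic, non-chelated phenol, whereas the 5-OH is held in a hydrogen bond to C4=O, so mono-protection at O7 is expected.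

**Step 2**
Reactants: 2 5-hydroxy-7-(methoxymethoxy)-4H-chromen-4-one
Product: 3 5-hydroxy-6-iodo-7-(methoxymethoxy)-4H-chromen-4-one
Conditions: BnMe3N·ICl2 (1.05 equiv), CaCO3, CH2Cl2/MeOH, rt
Reagents that add atoms: benzyltrimethylammonium dichloroiodate, C[N+](C)(C)Cc1ccccc1.Cl[I-]Cl
Why: Electrophilic aromatic iodination; the hydrogen-bonded 5-OH should direct the iodine to its free ortho position C6 (the known behaviour of 5-hydroxy-7-alkoxy-chromones and -flavones with this reagent), and CaCO3 buffers the HCl so the MOM acetal survives.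

**Step 3**
Reactants: 3 5-hydroxy-6-iodo-7-(methoxymethoxy)-4H-chromen-4-one
Product: 4 6-iodo-5-methoxy-7-(methoxymethoxy)-4H-chromen-4-one
Conditions: MeI (3 equiv), K2CO3, DMF, 40 °C
Reagents that add atoms: iodomethane, CI
Why: Williamson O-methylation of the chelated 5-OH, made more acidic by the ortho iodine; it is done at the chromone stage because no base-labile stereocentre exists yet.

**Step 4**
Reactants: 5 4-bromobenzene-1,3-diol
Product: 6 1-bromo-2,4-bis(methoxymethoxy)benzene
Conditions: MOMCl (2.5 equiv), i-Pr2NEt, CH2Cl2, 0 °C to rt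
Reagents that add atoms: chloromethyl methyl ether, COCCl
Why: Double MOM protection (Williamson-type) of both phenols, giving acetals that tolerate organolithium and Rh chemistry.

**Step 5**
Reactants: 6 1-bromo-2,4-bis(methoxymethoxy)benzene
Product: 9 [2,4-bis(methoxymethoxy)phenyl]boronic acid, via 2,4-bis(methoxymethoxy)phenyllithium 7 (not isolated), via lithium aryltriisopropoxyborate 8 (not isolated)
Conditions: n-BuLi, THF, −78 °C; B(Oi-Pr)3, −78 °C to rt; sat. aq. NH4Cl
Reagents that add atoms: triisopropyl borate, CC(C)OB(OC(C)C)OC(C)C; water, O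
Why: Bromine–lithium exchange followed by borylation; exchange at −78 °C is faster than ortho-lithiation between the two OMOM groups, so boron enters at the carbon that carried bromine.

**Step 6**
Reactants: 4 6-iodo-5-methoxy-7-(methoxymethoxy)-4H-chromen-4-one; 9 [2,4-bis(methoxymethoxy)phenyl]boronic acid
Product: 10 (2S)-2-[2,4-bis(methoxymethoxy)phenyl]-6-iodo-5-methoxy-7-(methoxymethoxy)-2,3-dihydro-4H-chromen-4-one
Conditions: [Rh(OH)(cod)]2 (2.5 mol %), (S)-MeO-F12-BIPHEP (5.5 mol %), 9 (3 equiv), toluene/H2O, 30 °C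
Reagents that add atoms: none
Why: Rh-catalysed asymmetric 1,4-addition of an arylboronic acid to a chromone (Hayashi–Miyaura type), in which the C2 stereocentre is set by catalyst control as the aryl–Rh species inserts into C2=C3; the (S)-ligand is expected, by analogy with cyclic enones, to give 2S (the sense is to be verified once and the ligand antipode used otherwise), the base-free medium avoids retro-oxa-Michael racemisation, and the hindered C6–I bond should be inert to Rh(I) at this temperature.

**Step 7**
Reactants: 11 (R)-lavandulol, (2R)-5-methyl-2-(prop-1-en-2-yl)hex-4-en-1-ol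
Product: 12 (3S)-3-(hydroxymethyl)-2,6-dimethylhept-5-en-2-ol
Conditions: Mn(dpm)3 (5 mol %), PhSiH3 (1.2 equiv), O2 (1 atm), i-PrOH, 0 °C to rt
Reagents that add atoms: dioxygen, O=O
Why: Mukaiyama hydration (metal-hydride hydrogen-atom transfer, Markovnikov); the 1,1-disubstituted isopropenyl alkene should accept the hydrogen atom faster than the trisubstituted prenyl alkene, and the neighbouring stereocentre is not involved.

**Step 8**
Reactants: 12 (3S)-3-(hydroxymethyl)-2,6-dimethylhept-5-en-2-ol
Product: 13 (3R)-3-(iodomethyl)-2,6-dimethylhept-5-en-2-ol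
Conditions: PPh3, imidazole, I2 (premixed), CH2Cl2, 0 °C; then 12, rt
Reagents that add atoms: iodine, II
Why: Appel-type iodination (Garegg–Samuelsson conditions) that activates only the primary alcohol; premixing the reagents leaves no free iodine for iodoetherification of the prenyl alkene, and the tertiary alcohol does not react.

**Step 9**
Reactants: 13 (3R)-3-(iodomethyl)-2,6-dimethylhept-5-en-2-ol
Product: 14 triethyl{[(3R)-3-(iodomethyl)-2,6-dimethylhept-5-en-2-yl]oxy}silane
Conditions: TESOTf, 2,6-lutidine, CH2Cl2, −78 to 0 °C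
Reagents that add atoms: triethylsilyl trifluoromethanesulfonate, CC[Si](CC)(CC)OS(=O)(=O)C(F)(F)F
Why: Silyl triflate silylation of the hindered tertiary alcohol, which removes the acidic proton before the organozinc is made and gives a group that falls off in the final acidic step.

**Step 10**
Reactants: 14 triethyl{[(3R)-3-(iodomethyl)-2,6-dimethylhept-5-en-2-yl]oxy}silane; 10 (2S)-2-[2,4-bis(methoxymethoxy)phenyl]-6-iodo-5-methoxy-7-(methoxymethoxy)-2,3-dihydro-4H-chromen-4-one
Product: 16 (2S)-2-[2,4-bis(methoxymethoxy)phenyl]-5-methoxy-7-(methoxymethoxy)-6-{(2S)-5-methyl-2-[2-(triethylsilyloxy)propan-2-yl]hex-4-en-1-yl}-2,3-dihydro-4H-chromen-4-one, via alkylzinc iodide 15 (not isolated)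
Conditions: Zn dust (activated by TMSCl/1,2-dibromoethane), LiCl, THF, 40 °C; solution of 15 decanted from zinc; then 10, Pd2(dba)3 (2.5 mol %), SPhos (10 mol %), THF/NMP, 45 °C
Reagents that add atoms: none
Why: Zinc inserts into the primary C–I bond of 14 (LiCl-assisted) to give 15; Pd(0)/SPhos then adds oxidatively to the C6–I bond of 10, the alkyl group is transferred from zinc to palladium, and reductive elimination forms the C6–CH2 bond. The closest known reaction type is the Negishi coupling of β-branched primary alkylzinc iodides with ortho,ortho'-disubstituted aryl iodides under dialkylbiarylphosphine–palladium catalysis. No ring is closed and no stereocentre is created: the side-chain stereocentre is β to zinc and takes no part in any bond made or broken, and C2 of ring C should be preserved because the medium contains no base that could start a retro-oxa-Michael opening. The step needs reductive elimination to outrun β-hydride elimination at the crowded aryl(alkyl)palladium stage, which the bulky electron-rich ligand is chosen to secure, and it needs the alkylzinc to ignore the C4 ketone, which its low nucleophilicity ensures. The site of coupling is fixed in advance by the iodine at C6.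

**Step 11**
Reactants: 16 (2S)-2-[2,4-bis(methoxymethoxy)phenyl]-5-methoxy-7-(methoxymethoxy)-6-{(2S)-5-methyl-2-[2-(triethylsilyloxy)propan-2-yl]hex-4-en-1-yl}-2,3-dihydro-4H-chromen-4-one
Product: 17 (2S)-2-(2,4-dihydroxyphenyl)-7-hydroxy-6-[(2S)-2-(2-hydroxypropan-2-yl)-5-methylhex-4-en-1-yl]-5-methoxy-2,3-dihydro-4H-chromen-4-one
Conditions: 3 M aq. HCl/MeOH/THF, rt to 35 °C, monitored; NaHCO3 quench
Reagents that add atoms: none
Why: Acid-catalysed solvolysis of the three aryl MOM acetals and the tertiary TES ether; dilute methanolic acid near room temperature should spare the non-benzylic tertiary alcohol, the trisubstituted alkene, the aryl methyl ether and the C2 configuration.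

**Compound list**
1 | 5,7-dihydroxy-4H-chromen-4-one | O=c1ccoc2cc(O)cc(O)c12 | starting material
2 | 5-hydroxy-7-(methoxymethoxy)-4H-chromen-4-one | O=c1ccoc2cc(OCOC)cc(O)c12 | intermediate
3 | 5-hydroxy-6-iodo-7-(methoxymethoxy)-4H-chromen-4-one | O=c1ccoc2cc(OCOC)c(I)c(O)c12 | intermediate
4 | 6-iodo-5-methoxy-7-(methoxymethoxy)-4H-chromen-4-one | O=c1ccoc2cc(OCOC)c(I)c(OC)c12 | intermediate
5 | 4-bromobenzene-1,3-diol (4-bromoresorcinol) | Oc1ccc(Br)c(O)c1 | starting material
6 | 1-bromo-2,4-bis(methoxymethoxy)benzene | Brc1ccc(OCOC)cc1OCOC | intermediate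
7 | [2,4-bis(methoxymethoxy)phenyl]lithium | [Li]c1ccc(OCOC)cc1OCOC | intermediate (not isolated)
8 | lithium [2,4-bis(methoxymethoxy)phenyl]tri(propan-2-yloxy)borate | [Li+].CC(C)O[B-](OC(C)C)(OC(C)C)c1ccc(OCOC)cc1OCOC | intermediate (not isolated)
9 | [2,4-bis(methoxymethoxy)phenyl]boronic acid | OB(O)c1ccc(OCOC)cc1OCOC | intermediate
10 | (2S)-2-[2,4-bis(methoxymethoxy)phenyl]-6-iodo-5-methoxy-7-(methoxymethoxy)-2,3-dihydro-4H-chromen-4-one | COc1c(I)c(OCOC)cc2c1C(=O)C[C@@H](c1ccc(OCOC)cc1OCOC)O2 | intermediate
11 | (R)-lavandulol, (2R)-5-methyl-2-(prop-1-en-2-yl)hex-4-en-1-ol | OC[C@H](CC=C(C)C)C(C)=C | starting material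
12 | (3S)-3-(hydroxymethyl)-2,6-dimethylhept-5-en-2-ol | OC[C@H](CC=C(C)C)C(C)(C)O | intermediate
13 | (3R)-3-(iodomethyl)-2,6-dimethylhept-5-en-2-ol | IC[C@H](CC=C(C)C)C(C)(C)O | intermediate
14 | triethyl{[(3R)-3-(iodomethyl)-2,6-dimethylhept-5-en-2-yl]oxy}silane | IC[C@H](CC=C(C)C)C(C)(C)O[Si](CC)(CC)CC | intermediate
15 | {(2R)-5-methyl-2-[2-(triethylsilyloxy)propan-2-yl]hex-4-en-1-yl}zinc iodide | I[Zn]C[C@H](CC=C(C)C)C(C)(C)O[Si](CC)(CC)CC | intermediate (not isolated)
16 | (2S)-2-[2,4-bis(methoxymethoxy)phenyl]-5-methoxy-7-(methoxymethoxy)-6-{(2S)-5-methyl-2-[2-(triethylsilyloxy)propan-2-yl]hex-4-en-1-yl}-2,3-dihydro-4H-chromen-4-one | COc1c(C[C@H](CC=C(C)C)C(C)(C)O[Si](CC)(CC)CC)c(OCOC)cc2c1C(=O)C[C@@H](c1ccc(OCOC)cc1OCOC)O2 | intermediate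
17 | (2S)-2-(2,4-dihydroxyphenyl)-7-hydroxy-6-[(2S)-2-(2-hydroxypropan-2-yl)-5-methylhex-4-en-1-yl]-5-methoxy-2,3-dihydro-4H-chromen-4-one | COc1c(C[C@H](CC=C(C)C)C(C)(C)O)c(O)cc2c1C(=O)C[C@@H](c1ccc(O)cc1O)O2 | target

**Step count.** Total: 11 steps. Longest linear sequence: 6 steps (1, 2, 3, 6, 10, 11).

**Steps most likely to fail**

Step 6. Aryl transfer may be slow or poorly face-selective: the ortho-alkoxy boronic acid can lose boron by protonolysis before it inserts, the 5-methoxy-6-iodo substitution may erode facial discrimination, and oxidative addition at C–I could compete. The fallback sets out from 4 and 6 and returns at 10. Chromone 4 is degraded with aqueous NaOH (ring opening and retro-Claisen loss of formate) to 1-[6-hydroxy-3-iodo-2-methoxy-4-(methoxymethoxy)phenyl]ethan-1-one F1. Aryllithium 7, made from 6 as in step 5, is quenched with DMF to give 2,4-bis(methoxymethoxy)benzaldehyde F2. Claisen–Schmidt condensation of F1 and F2 (KOH, EtOH) gives the (E)-2'-hydroxychalcone F3, which is cyclised by oxa-Michael addition (NaOAc, EtOH, reflux) to the racemic flavanone F4. Preparative HPLC on a chiral stationary phase separates 10 from its (2R)-antipode F5.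

Step 10. Reductive elimination at the doubly ortho-substituted aryl(alkyl)palladium intermediate may be outpaced by β-hydride elimination and reduction of the C–I bond, or zinc salts may open ring C and erode C2. The fallback sets out from 14 and 4 and returns at 16; it couples at the chromone stage, where no C2 stereocentre exists and a basic, more nucleophilic boron partner is acceptable. Iodide 14 is converted with t-BuLi (2 equiv, Et2O, −78 °C) into the alkyllithium F6, which is trapped with B-methoxy-9-BBN as the lithium alkyl(methoxy)borinate F7. B-alkyl Suzuki–Miyaura coupling of F7 with 4 (PdCl2(dppf), AsPh3, K3PO4, DMF/H2O, rt) gives the 6-alkylchromone F8. Rh-catalysed asymmetric 1,4-addition of 9 to F8 under the conditions of step 6 then gives 16.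

Step 7. Chemoselectivity between the two alkenes may be lost: hydrogen-atom transfer to the trisubstituted alkene would give over-hydration and a mixture of regioisomers. The fallback sets out from 11 and returns at 12. It relies on oxymercuration, which strongly prefers 1,1-disubstituted alkenes, after the primary hydroxyl is masked so that it cannot cyclise onto the prenyl alkene. Alcohol 11 is silylated (TBSCl, imidazole) to the lavandulyl TBS ether F9. Hg(OAc)2 in THF/H2O gives the β-hydroxyalkylmercury acetate F10, which NaBH4/NaOH reduces to the tertiary alcohol F11. TBAF then releases 12.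

**Further compounds**
F1 | step 6 | 1-[6-hydroxy-3-iodo-2-methoxy-4-(methoxymethoxy)phenyl]ethan-1-one | CC(=O)c1c(O)cc(OCOC)c(I)c1OC
F2 | step 6 | 2,4-bis(methoxymethoxy)benzaldehyde | O=Cc1ccc(OCOC)cc1OCOC
F3 | step 6 | (E)-3-[2,4-bis(methoxymethoxy)phenyl]-1-[6-hydroxy-3-iodo-2-methoxy-4-(methoxymethoxy)phenyl]prop-2-en-1-one | COc1c(I)c(OCOC)cc(O)c1C(=O)/C=C/c1ccc(OCOC)cc1OCOC
F4 | step 6 | racemic 2-[2,4-bis(methoxymethoxy)phenyl]-6-iodo-5-methoxy-7-(methoxymethoxy)-2,3-dihydro-4H-chromen-4-one | COc1c(I)c(OCOC)cc2c1C(=O)CC(c1ccc(OCOC)cc1OCOC)O2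
F5 | step 6 | (2R)-2-[2,4-bis(methoxymethoxy)phenyl]-6-iodo-5-methoxy-7-(methoxymethoxy)-2,3-dihydro-4H-chromen-4-one | COc1c(I)c(OCOC)cc2c1C(=O)C[C@H](c1ccc(OCOC)cc1OCOC)O2
F6 | step 10 | {(2R)-5-methyl-2-[2-(triethylsilyloxy)propan-2-yl]hex-4-en-1-yl}lithium | [Li]C[C@H](CC=C(C)C)C(C)(C)O[Si](CC)(CC)CC
F7 | step 10 | lithium 9-methoxy-9-{(2R)-5-methyl-2-[2-(triethylsilyloxy)propan-2-yl]hex-4-en-1-yl}-9-boranuidabicyclo[3.3.1]nonane | [Li+].CO[B-]1(C[C@H](CC=C(C)C)C(C)(C)O[Si](CC)(CC)CC)C2CCCC1CCC2
F8 | step 10 | 5-methoxy-7-(methoxymethoxy)-6-{(2S)-5-methyl-2-[2-(triethylsilyloxy)propan-2-yl]hex-4-en-1-yl}-4H-chromen-4-one | COc1c(C[C@H](CC=C(C)C)C(C)(C)O[Si](CC)(CC)CC)c(OCOC)cc2occc(=O)c12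
F9 | step 7 | tert-butyldimethyl{[(2R)-5-methyl-2-(prop-1-en-2-yl)hex-4-en-1-yl]oxy}silane | CC(C)(C)[Si](C)(C)OC[C@H](CC=C(C)C)C(C)=C
F10 | step 7 | (acetato){(3S)-3-[(tert-butyldimethylsilyloxy)methyl]-2-hydroxy-2,6-dimethylhept-5-en-1-yl}mercury | CC(C)(C)[Si](C)(C)OC[C@H](CC=C(C)C)C(C)(O)C[Hg]OC(C)=O
F11 | step 7 | (3S)-3-[(tert-butyldimethylsilyloxy)methyl]-2,6-dimethylhept-5-en-2-ol | CC(C)(C)[Si](C)(C)OC[C@H](CC=C(C)C)C(C)(C)O
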